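Cuts: (a) C1''–C2'' of the geranyl chain (ArCH2–CH=); (b) C2–C1' between ring C and ring B; (c) C6–C1'' between ring A and its CH2; (d) C3''–CH3 and C3''–C4'' inside the C9 piece.
Enabling feature: C1'' sits on C6 of ring A between C5–OH and C7–OH, so it is an ortho-hydroxybenzyl carbon. Loss of a leaving group from it turns ring A into a C7=O/C6=CH2 ortho-quinone methide, and that oxygen can hold the boron that delivers C2''.
Forward: no ring is built, since rings A/C come intact from 5,7-dihydroxychromone. C6 is iodinated and methoxymethylated (C1'' enters as CH2OMe), ring B is added at C2, and O7 is freed. The C9 alkenylboronic acid (bromide + acetylide, methylalumination, iodide, boronic acid) is joined last on the unprotected triol.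
Stereochemistry: C2 (S) comes from a Rh/(S)-diphosphine 1,4-addition and is kept by avoiding base afterwards. The 2''E alkene comes from syn-carboalumination and is carried with retention through I, Li, B and the final transfer.

Key step: step 9

Assumption: 1, 2, 9, 12 and 14 are taken as catalogue compounds; the sense of induction in step 7 is assigned by analogy with 2-cyclohexenone.

Step 1
Reactants: 1 5-bromo-2-methylpent-2-ene; 2 lithium acetylide–ethylenediamine complex
Product: 3 6-methylhept-5-en-1-yne
Conditions: DMSO, 10 °C → rt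
Reagents that add atoms: none
Why: SN2 alkylation of acetylide by an unhindered primary homoallylic bromide in a dipolar aprotic solvent should outrun elimination.

Step 2
Reactants: 3 6-methylhept-5-en-1-yne
Product: 5 (E)-1-iodo-2,6-dimethylhepta-1,5-diene, via alkenyldimethylalane 4 (not isolated)
Conditions: Me3Al, Cp2ZrCl2 (cat.), CH2Cl2, 0 °C → rt; then I2, THF, −30 → 0 °C
Reagents that add atoms: trimethylaluminium C[Al](C)C; iodine II
Why: Negishi Zr-catalysed carboalumination adds Me and Al syn across the terminal alkyne with Al at the terminus, and iodinolysis of the C–Al bond goes with retention, which fixes the E trisubstituted alkene while the isolated trisubstituted alkene is left alone.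

Step 3
Reactants: 5 (E)-1-iodo-2,6-dimethylhepta-1,5-diene
Product: 8 (E)-(2,6-dimethylhepta-1,5-dien-1-yl)boronic acid, via alkenyllithium 6 (not isolated), via lithium alkenyltriisopropoxyborate 7 (not isolated)
Conditions: B(OiPr)3, n-BuLi, toluene–THF, −78 °C (in situ quench); 1 M HCl, 0 °C
Reagents that add atoms: triisopropyl borate CC(C)OB(OC(C)C)OC(C)C; water O
Why: Iodine–lithium exchange and borate capture both retain configuration at the sp2 carbon, and mild acidic hydrolysis of the ate complex releases the boronic acid.

Step 4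
Reactants: 9 5,7-dihydroxy-4H-chromen-4-one
Product: 10 5-hydroxy-7-(methoxymethoxy)-4H-chromen-4-one
Conditions: MOMCl (1.1 equiv), K2CO3, acetone, 0 °C → rt
Reagents that add atoms: chloromethyl methyl ether COCCl
Why: Williamson-type O-alkylation picks the acidic, non-chelated 7-OH because the 5-OH is locked in a hydrogen bond to C4=O.

Step 5
Reactants: 10 5-hydroxy-7-(methoxymethoxy)-4H-chromen-4-one
Product: 11 5-hydroxy-6-iodo-7-(methoxymethoxy)-4H-chromen-4-one
Conditions: BnMe3N·ICl2 (1.0 equiv), CaCO3, CH2Cl2–MeOH, rt
Reagents that add atoms: benzyltrimethylammonium dichloroiodate C[N+](C)(C)Cc1ccccc1.Cl[I-]Cl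
Why: Electrophilic aromatic iodination is steered ortho to the only free phenol (5-OH), hence to C6 between O5 and O7, as is established for 5-hydroxy-7-alkoxy-flavones with this reagent, and CaCO3 takes up the HCl so that the MOM acetal survives.

Step 6
Reactants: 11 5-hydroxy-6-iodo-7-(methoxymethoxy)-4H-chromen-4-one; 12 tributyl(methoxymethyl)stannane
Product: 13 5-hydroxy-6-(methoxymethyl)-7-(methoxymethoxy)-4H-chromen-4-one
Conditions: Pd(PPh3)4 (cat.), CuI (cat.), 1,4-dioxane, 90 °C
Reagents that add atoms: none
Why: Migita–Kosugi–Stille coupling of an aryl iodide with an α-alkoxymethylstannane places C1'' on C6 at the benzylic-ether oxidation level under neutral conditions that spare the base-sensitive pyrone ring, the free phenol and the MOM group.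

Step 7
Reactants: 13 5-hydroxy-6-(methoxymethyl)-7-(methoxymethoxy)-4H-chromen-4-one; 14 (3-hydroxy-4-methoxyphenyl)boronic acid
Product: 15 (2S)-5-hydroxy-2-(3-hydroxy-4-methoxyphenyl)-6-(methoxymethyl)-7-(methoxymethoxy)chroman-4-one
Conditions: [Rh(OH)(cod)]2 (cat.), (S)-MeO-F12-BIPHEP (cat.), 14 (2 equiv), toluene–H2O, 25–35 °C
Reagents that add atoms: none
Why: In this Hayashi–Miyaura asymmetric 1,4-addition the aryl–Rh species on the electron-poor (S)-biaryl diphosphine inserts C2=C3 of the chromone from the face it also selects in 2-cyclohexenone, which sets C2 as S, while fast protonolysis in the neutral two-phase medium prevents opening of ring C and the benzylic ether stays latent because O7 is capped and the 5-OH is chelated.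

Step 8
Reactants: 15 (2S)-5-hydroxy-2-(3-hydroxy-4-methoxyphenyl)-6-(methoxymethyl)-7-(methoxymethoxy)chroman-4-one
Product: 16 (2S)-5,7-dihydroxy-2-(3-hydroxy-4-methoxyphenyl)-6-(methoxymethyl)chroman-4-one
Conditions: HCl (0.5 M) in MeOH, high dilution, 40 °C; used promptly
Reagents that add atoms: none
Why: Acid-catalysed acetal methanolysis frees O7, any ionisation of the C6 benzylic methyl ether is degenerate in methanol, dilution suppresses benzylation at C8, and C2 is safe because ring C opens readily only under base.

Step 9
Reactants: 16 (2S)-5,7-dihydroxy-2-(3-hydroxy-4-methoxyphenyl)-6-(methoxymethyl)chroman-4-one; 8 (E)-(2,6-dimethylhepta-1,5-dien-1-yl)boronic acid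
Product: 20 (2S)-6-geranylhesperetin (target), via O7 alkenylboronate half-ester 17 (not isolated), via quinone methide borate 18 (not isolated), via O7 aryl borate 19 (not isolated)
Conditions: 8 (1.5–2 equiv), 2,2'-biphenol (20 mol %), 4 Å MS, toluene–1,4-dioxane, 60–70 °C, slow addition of 16; then pH 6 phosphate buffer
Reagents that add atoms: none
Why: The boronic acid esterifies the acidic C7–OH (17), its boron binds the neighbouring benzylic OMe and pulls it off C1'' so that ring A collapses to the C7=O/C6=CH2 ortho-quinone methide still held on a four-coordinate alkenylborate (18), and the alkenyl carbon then migrates from boron to the exocyclic CH2 through a six-membered chair-like array (B–O7–C7–C6–C1''···C2''), which re-aromatises ring A (19). The closest known reaction type is the diol-catalysed conjugate addition of alkenylboronates to ortho-quinone methides released from ortho-hydroxybenzyl ethers, a vinylogous relative of the Petasis borono-Mannich reaction of salicylaldehydes. No ring is closed and no stereocentre is made; the E geometry of 8 is carried over because B–C is exchanged for C–C with retention, and C2 is untouched because the medium is never basic. The step needs C- over O-alkylation, C6 over C8, and alkenyl transfer rather than dimerisation or hetero-Diels–Alder capture of the quinone methide: the first two are fixed because the electrophilic carbon already sits on C6, the last by tethered delivery and the low stationary concentration of 18. Work-up hydrolyses the aryl borate 19 to the free triol, so no protecting group has to be removed in the presence of the acid-sensitive geranyl chain.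

Compound list
1 | 5-bromo-2-methylpent-2-ene | CC(C)=CCCBr | starting material
2 | lithium acetylide–ethylenediamine complex | [Li]C#C.NCCN | starting material
3 | 6-methylhept-5-en-1-yne | C#CCCC=C(C)C | intermediate
4 | (E)-(2,6-dimethylhepta-1,5-dien-1-yl)dimethylalane (not isolated) | C[Al](C)/C=C(\C)CCC=C(C)C | intermediate
5 | (E)-1-iodo-2,6-dimethylhepta-1,5-diene | I/C=C(\C)CCC=C(C)C | intermediate
6 | (E)-(2,6-dimethylhepta-1,5-dien-1-yl)lithium (not isolated) | [Li]/C=C(\C)CCC=C(C)C | intermediate
7 | lithium (E)-(2,6-dimethylhepta-1,5-dien-1-yl)triisopropoxyborate (not isolated) | [Li+].CC(C)O[B-](OC(C)C)(OC(C)C)/C=C(\C)CCC=C(C)C | intermediate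
8 | (E)-(2,6-dimethylhepta-1,5-dien-1-yl)boronic acid | OB(O)/C=C(\C)CCC=C(C)C | intermediate
9 | 5,7-dihydroxy-4H-chromen-4-one | O=c1ccoc2cc(O)cc(O)c12 | starting material
10 | 5-hydroxy-7-(methoxymethoxy)-4H-chromen-4-one | COCOc1cc(O)c2c(=O)ccoc2c1 | intermediate
11 | 5-hydroxy-6-iodo-7-(methoxymethoxy)-4H-chromen-4-one | COCOc1cc2occc(=O)c2c(O)c1I | intermediate
12 | tributyl(methoxymethyl)stannane | CCCC[Sn](CCCC)(CCCC)COC | starting material
13 | 5-hydroxy-6-(methoxymethyl)-7-(methoxymethoxy)-4H-chromen-4-one | COCOc1cc2occc(=O)c2c(O)c1COC | intermediate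
14 | (3-hydroxy-4-methoxyphenyl)boronic acid | COc1ccc(B(O)O)cc1O | starting material
15 | (2S)-5-hydroxy-2-(3-hydroxy-4-methoxyphenyl)-6-(methoxymethyl)-7-(methoxymethoxy)chroman-4-one | COc1ccc([C@@H]2CC(=O)c3c(cc(OCOC)c(COC)c3O)O2)cc1O | intermediate
16 | (2S)-5,7-dihydroxy-2-(3-hydroxy-4-methoxyphenyl)-6-(methoxymethyl)chroman-4-one | COc1ccc([C@@H]2CC(=O)c3c(cc(O)c(COC)c3O)O2)cc1O | intermediate
17 | O7 (E)-alkenylboronic half-ester of 16 (not isolated) | COc1ccc([C@@H]2CC(=O)c3c(cc(OB(O)/C=C(\C)CCC=C(C)C)c(COC)c3O)O2)cc1O | intermediate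
18 | C7=O/C6=CH2 ortho-quinone methide bound through O7 to the hydroxy(methoxy)alkenylborate (not isolated) | C=C1C(=[O+][B-](O)(OC)/C=C(\C)CCC=C(C)C)C=C2O[C@H](c3ccc(OC)c(O)c3)CC(=O)C2=C1O | intermediate
19 | O7 hydroxy(methoxy)boryl ester of the target (not isolated) | COc1ccc([C@@H]2CC(=O)c3c(cc(OB(O)OC)c(C/C=C(\C)CCC=C(C)C)c3O)O2)cc1O | intermediate
20 | (2S)-6-[(2E)-3,7-dimethylocta-2,6-dien-1-yl]-5,7-dihydroxy-2-(3-hydroxy-4-methoxyphenyl)chroman-4-one | COc1ccc([C@@H]2CC(=O)c3c(cc(O)c(C/C=C(\C)CCC=C(C)C)c3O)O2)cc1O | target

Total step count: 9. Longest linear sequence: 6 steps (steps 4–9, from 9 to 20). The side chain (steps 1–3) converges at step 9.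

Steps most likely to fail

Step 9.
- What may go wrong: release of the quinone methide may outrun alkenyl transfer. It would then be consumed by C8 of a second flavanone or by hetero-Diels–Alder addition to a trisubstituted alkene. Alternatively the boronic acid may protodeboronate before the primary ether ionises.
- Fallback: the same bond is made by two-electron Pd cross-coupling on a fully masked ring A instead of through a quinone methide.
- Setting out from 16, acetylation (Ac2O, pyridine, 0 °C) should give (2S)-5,7,3'-tri-O-acetyl-6-(methoxymethyl)hesperetin F1.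
- TMSBr in CH2Cl2 at 0 °C then attacks the most Lewis-basic oxygen, the dialkyl ether, to give the 6-(bromomethyl) triacetate F2.
- Alkenyllithium 6 is quenched with Bu3SnCl to (E)-tributyl(2,6-dimethylhepta-1,5-dien-1-yl)stannane F3.
- A neutral Migita–Kosugi–Stille coupling of the benzylic bromide with the stannane (Pd2(dba)3, AsPh3, THF, 50 °C) should give 6-geranylhesperetin triacetate F4.
- Acid-catalysed methanolysis (dilute HCl, MeOH, rt) comes back to the route at 20.

Step 6.
- What may go wrong: transmetalation of the sp3 alkoxymethyl group to a doubly ortho-substituted, electron-rich aryl–Pd may be slow, which allows protodeiodination or butyl transfer.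
- Fallback: the polarity is reversed, with an aryl nucleophile and a C1 electrophile and no palladium.
- Setting out from 11, O5 is capped (MOMCl, NaH, DMF) to give 6-iodo-5,7-bis(methoxymethoxy)-4H-chromen-4-one F5.
- Iodine–magnesium exchange (iPrMgCl·LiCl, THF, −40 °C) gives the C6 arylmagnesium chloride F6.
- This is alkylated in the flask by MOMCl to 6-(methoxymethyl)-5,7-bis(methoxymethoxy)-4H-chromen-4-one F7.
- Chelation-assisted cleavage of the peri 5-O-MOM group (catalytic HCl, MeOH, 0 °C) comes back to the route at 13.

Step 7.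
- What may go wrong: carbometalation of the electron-rich 5,7-dioxygenated chromone may be sluggish, facial selectivity may be poor, or enantiopurity may erode through reversible opening of ring C.
- Fallback: resolution takes the place of asymmetric C–C bond formation.
- Setting out from 13 and 14, an achiral Pd(II)-catalysed conjugate addition (Pd(OCOCF3)2, 2,2'-bipyridine, AcOH–THF–H2O, 60 °C) should give the racemic flavanone F8.
- Kinetic resolution follows by Noyori asymmetric transfer hydrogenation (RuCl[(R,R)-TsDPEN](p-cymene), HCO2H–Et3N, rt).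
- It should reduce the matched (2R)-ketone to the (2R,4R)-cis-flavan-4-ol F9, which is separated by chromatography, and leave the (2S)-ketone, which is 15.

Further compounds
F1 | step 9 | (2S)-5,7-diacetoxy-2-(3-acetoxy-4-methoxyphenyl)-6-(methoxymethyl)chroman-4-one | COc1ccc([C@@H]2CC(=O)c3c(cc(OC(C)=O)c(COC)c3OC(C)=O)O2)cc1OC(C)=O
F2 | step 9 | (2S)-5,7-diacetoxy-2-(3-acetoxy-4-methoxyphenyl)-6-(bromomethyl)chroman-4-one | COc1ccc([C@@H]2CC(=O)c3c(cc(OC(C)=O)c(CBr)c3OC(C)=O)O2)cc1OC(C)=O
F3 | step 9 | (E)-tributyl(2,6-dimethylhepta-1,5-dien-1-yl)stannane | CCCC[Sn](CCCC)(CCCC)/C=C(\C)CCC=C(C)C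
F4 | step 9 | (2S)-5,7-diacetoxy-2-(3-acetoxy-4-methoxyphenyl)-6-[(2E)-3,7-dimethylocta-2,6-dien-1-yl]chroman-4-one | COc1ccc([C@@H]2CC(=O)c3c(cc(OC(C)=O)c(C/C=C(\C)CCC=C(C)C)c3OC(C)=O)O2)cc1OC(C)=O
F5 | step 6 | 6-iodo-5,7-bis(methoxymethoxy)-4H-chromen-4-one | COCOc1cc2occc(=O)c2c(OCOC)c1I
F6 | step 6 | [5,7-bis(methoxymethoxy)-4-oxo-4H-chromen-6-yl]magnesium chloride | COCOc1cc2occc(=O)c2c(OCOC)c1[Mg]Cl
F7 | step 6 | 6-(methoxymethyl)-5,7-bis(methoxymethoxy)-4H-chromen-4-one | COCOc1cc2occc(=O)c2c(OCOC)c1COC
F8 | step 7 | racemic 5-hydroxy-2-(3-hydroxy-4-methoxyphenyl)-6-(methoxymethyl)-7-(methoxymethoxy)chroman-4-one | COc1ccc(C2CC(=O)c3c(cc(OCOC)c(COC)c3O)O2)cc1O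
F9 | step 7 | (2R,4R)-2-(3-hydroxy-4-methoxyphenyl)-6-(methoxymethyl)-7-(methoxymethoxy)chroman-4,5-diol | COc1ccc([C@H]2C[C@@H](O)c3c(cc(OCOC)c(COC)c3O)O2)cc1O
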